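**Retrosynthetic overview**
- Target ⇒ global hydrogenolysis of a tri-benzyl precursor (two ArOBn, one CO2Bn) ⇒ diimide reduction of the alkene from a cross-metathesis between a (3R)-3-allyl-dihydroisocoumarin and benzyl (S)-but-3-en-2-yl succinate (side-chain carbinol from the chiral pool).
- 3-Allyl lactone ⇒ Br/Li exchange, CO2 and lactonisation of an (R)-bromo-homoallylic alcohol; the lactone is the only ring made (the arene is bought) and it is closed after the key step.
- Key C–C bond (C3–C1′): intermolecular Brown asymmetric carbonyl allylation of a 2-arylacetaldehyde with B-allyldiisopinocampheylborane; this sets C3 (R).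
- Arylacetaldehyde ⇒ Wittig one-carbon homologation of the benzaldehyde obtained by ortho-lithiation/formylation of O,O-dibenzyl bromohydroquinone.

Assumption: the allylborane (1 M pentane solution; the same reagent is obtained from (+)-Ipc2BOMe and allylMgBr) and (S)-but-3-en-2-ol are bought as single enantiomers. The facial selectivity of the allylborane is assigned from Brown's empirical rule, not re-derived here; the configuration of the alcohol from step 5 should be confirmed by Mosher ester analysis.

**Step 1**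
Reactants: 1 2-bromobenzene-1,4-diol
Product: 2 1,4-bis(benzyloxy)-2-bromobenzene
Conditions: BnBr (2.3 equiv), K2CO3 (3 equiv), DMF, rt → 50 °C, N2
Reagents that add atoms: benzyl bromide, BrCc1ccccc1
Why: Williamson etherification of both phenols; benzyl survives the organolithium, Wittig, acid, borane, Ru and diimide steps and leaves by hydrogenolysis at the very end.

**Step 2**
Reactants: 2 1,4-bis(benzyloxy)-2-bromobenzene
Product: 4 3,6-bis(benzyloxy)-2-bromobenzaldehyde, via aryllithium 3 (not isolated)
Conditions: LDA (1.2 equiv), THF, −78 °C, 1 h; DMF (3 equiv), −78 → 0 °C; 1 M HCl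
Reagents that add atoms: N,N-dimethylformamide, CN(C)C=O
Why: Directed ortho-lithiation/formylation: the C–H flanked by Br and OBn is the most acidic, non-nucleophilic LDA at −78 °C removes it without Br/Li exchange or aryne formation, and DMF traps the aryllithium as the aldehyde.

**Step 3**
Reactants: 4 3,6-bis(benzyloxy)-2-bromobenzaldehyde
Product: 5 1,4-bis(benzyloxy)-2-bromo-3-(2-methoxyethenyl)benzene (E/Z mixture)
Conditions: Ph3P(CH2OMe)Cl (1.5 equiv), KOtBu (1.45 equiv), THF, 0 °C → rt
Reagents that add atoms: (methoxymethyl)triphenylphosphonium chloride, COC[P+](c1ccccc1)(c1ccccc1)c1ccccc1.[Cl-]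
Why: Wittig methoxymethylenation works even on 2,6-disubstituted benzaldehydes, and the E/Z ratio is irrelevant because both isomers hydrolyse to the same aldehyde.

**Step 4**
Reactants: 5 1,4-bis(benzyloxy)-2-bromo-3-(2-methoxyethenyl)benzene
Product: 6 2-[3,6-bis(benzyloxy)-2-bromophenyl]acetaldehyde
Conditions: 2 M aq. HCl, THF, 50 °C, N2; used crude at once
Reagents that add atoms: water, O
Why: Acid-catalysed enol-ether hydrolysis (C-protonation, hydration of the oxocarbenium ion, loss of MeOH) completes the one-carbon homologation, and aryl benzyl ethers and the aryl bromide are inert to dilute aqueous acid.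

**Step 5 (key step)**
Reactants: 6 2-[3,6-bis(benzyloxy)-2-bromophenyl]acetaldehyde; 7 (−)-B-allyldiisopinocampheylborane (both isopinocampheyl groups derived from (−)-α-pinene)
Product: 9 (2R)-1-[3,6-bis(benzyloxy)-2-bromophenyl]pent-4-en-2-ol, via borinate 8 (not isolated)
Conditions: 7 (1.3 equiv, salt-free, 1 M in pentane), Et2O, −78 °C, 2 h; then 3 M NaOH, 30 % H2O2, 0 °C → rt
Reagents that add atoms: none
Why: Brown asymmetric carbonyl allylation through a closed chair (Zimmerman–Traxler) transition state: the (−)-α-pinene-derived reagent attacks the Re face (its antipode gives (S)-1-phenylbut-3-en-1-ol from PhCHO, and CH2Ar outranks allyl just as Ph does), so the C3–C1′ bond and the (R)-carbinol are set under reagent control (typically ≥ 92–96 % ee) without enolising the aldehyde.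

**Step 6**
Reactants: 9 (2R)-1-[3,6-bis(benzyloxy)-2-bromophenyl]pent-4-en-2-ol
Product: 12 (3R)-5,8-bis(benzyloxy)-3-(prop-2-en-1-yl)-3,4-dihydro-1H-isochromen-1-one, via dilithio species 10 (not isolated), via hydroxy acid 11 (not isolated)
Conditions: n-BuLi (2.2 equiv), THF, −78 °C, 20 min; CO2 (g), −78 → 0 °C; 1 M HCl; then TsOH·H2O (5 mol %), PhMe, 60 °C
Reagents that add atoms: carbon dioxide, O=C=O
Why: Bromine–lithium exchange on the lithium alkoxide (much faster at −78 °C than attack on the benzyl ethers or the alkene), carboxylation and acid-promoted δ-lactonisation build the dihydroisocoumarin ring without touching the C3–O bond, so the (R) centre is retained.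

**Step 7**
Reactants: 13 (2S)-but-3-en-2-ol; 14 4-(benzyloxy)-4-oxobutanoic acid (monobenzyl succinate)
Product: 15 benzyl (2S)-but-3-en-2-yl butanedioate
Conditions: DCC (1.1 equiv), DMAP (0.1 equiv), CH2Cl2, 0 °C → rt
Reagents that add atoms: none
Why: Steglich esterification acylates the alcohol oxygen without breaking the C–O bond, so the (S) centre from the chiral pool is carried over unchanged.

**Step 8**
Reactants: 12 (3R)-5,8-bis(benzyloxy)-3-(prop-2-en-1-yl)-3,4-dihydro-1H-isochromen-1-one; 15 benzyl (2S)-but-3-en-2-yl butanedioate (3 equiv)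
Product: 16 benzyl (2S,3E)-5-[(3R)-5,8-bis(benzyloxy)-1-oxo-3,4-dihydro-1H-isochromen-3-yl]pent-3-en-2-yl butanedioate
Conditions: Hoveyda–Grubbs II (5 mol %), CH2Cl2, 40 °C, Ar sparge
Reagents that add atoms: none
Why: Olefin cross-metathesis of a type I terminal alkene with an excess of the slowly dimerising secondary allylic ester gives mainly the E cross-product with loss of ethene; neither stereocentre is involved and the alkene geometry is erased in the next step.

**Step 9**
Reactants: 16 benzyl (2S,3E)-5-[(3R)-5,8-bis(benzyloxy)-1-oxo-3,4-dihydro-1H-isochromen-3-yl]pent-3-en-2-yl butanedioate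
Product: 17 benzyl (2S)-5-[(3R)-5,8-bis(benzyloxy)-1-oxo-3,4-dihydro-1H-isochromen-3-yl]pentan-2-yl butanedioate
Conditions: TsNHNH2 (10 equiv), NaOAc (12 equiv), DME/H2O 1:1, 85 °C
Reagents that add atoms: none
Why: Diimide reduction (concerted syn transfer of H2 from HN=NH made in situ) saturates only the C=C bond and avoids the allylic C–O hydrogenolysis and premature debenzylation that Pd/H2 could cause.

**Step 10**
Reactants: 17 benzyl (2S)-5-[(3R)-5,8-bis(benzyloxy)-1-oxo-3,4-dihydro-1H-isochromen-3-yl]pentan-2-yl butanedioate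
Product: 18 Aspergimarin B, 4-{[(2S)-5-[(3R)-5,8-dihydroxy-1-oxo-3,4-dihydro-1H-isochromen-3-yl]pentan-2-yl]oxy}-4-oxobutanoic acid
Conditions: H2 (1 atm), 10 % Pd/C, EtOAc/EtOH, rt; filtered and concentrated under N2
Reagents that add atoms: none
Why: Catalytic hydrogenolysis removes the two aryl benzyl ethers and the benzyl ester under neutral conditions that leave the lactone, the secondary succinate ester and both stereocentres untouched.

**Compound list**
1 | 2-bromobenzene-1,4-diol | Oc1ccc(O)c(Br)c1 | starting material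
2 | 1,4-bis(benzyloxy)-2-bromobenzene | Brc1cc(OCc2ccccc2)ccc1OCc1ccccc1 | intermediate
3 | [3,6-bis(benzyloxy)-2-bromophenyl]lithium | [Li]c1c(Br)c(OCc2ccccc2)ccc1OCc1ccccc1 | intermediate
4 | 3,6-bis(benzyloxy)-2-bromobenzaldehyde | O=Cc1c(Br)c(OCc2ccccc2)ccc1OCc1ccccc1 | intermediate
5 | 1,4-bis(benzyloxy)-2-bromo-3-(2-methoxyethenyl)benzene (E/Z mixture) | COC=Cc1c(Br)c(OCc2ccccc2)ccc1OCc1ccccc1 | intermediate
6 | 2-[3,6-bis(benzyloxy)-2-bromophenyl]acetaldehyde | O=CCc1c(Br)c(OCc2ccccc2)ccc1OCc1ccccc1 | intermediate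
7 | (−)-B-allyldiisopinocampheylborane (Ipc groups from (−)-α-pinene) | C=CCB([C@H]1C[C@H]2C[C@@H]([C@@H]1C)C2(C)C)[C@H]1C[C@H]2C[C@@H]([C@@H]1C)C2(C)C | starting material
8 | (2R)-1-[3,6-bis(benzyloxy)-2-bromophenyl]pent-4-en-2-yl diisopinocampheylborinate | C=CC[C@@H](OB([C@H]1C[C@H]2C[C@@H]([C@@H]1C)C2(C)C)[C@H]1C[C@H]2C[C@@H]([C@@H]1C)C2(C)C)Cc1c(Br)c(OCc2ccccc2)ccc1OCc1ccccc1 | intermediate
9 | (2R)-1-[3,6-bis(benzyloxy)-2-bromophenyl]pent-4-en-2-ol | C=CC[C@@H](O)Cc1c(Br)c(OCc2ccccc2)ccc1OCc1ccccc1 | intermediate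
10 | lithium (2R)-1-[3,6-bis(benzyloxy)-2-lithiophenyl]pent-4-en-2-olate | C=CC[C@@H](O[Li])Cc1c([Li])c(OCc2ccccc2)ccc1OCc1ccccc1 | intermediate
11 | 3,6-bis(benzyloxy)-2-[(2R)-2-hydroxypent-4-en-1-yl]benzoic acid | C=CC[C@@H](O)Cc1c(C(=O)O)c(OCc2ccccc2)ccc1OCc1ccccc1 | intermediate
12 | (3R)-5,8-bis(benzyloxy)-3-(prop-2-en-1-yl)-3,4-dihydro-1H-isochromen-1-one | C=CC[C@@H]1Cc2c(OCc3ccccc3)ccc(OCc3ccccc3)c2C(=O)O1 | intermediate
13 | (2S)-but-3-en-2-ol | C=C[C@H](C)O | starting material
14 | 4-(benzyloxy)-4-oxobutanoic acid | OC(=O)CCC(=O)OCc1ccccc1 | starting material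
15 | benzyl (2S)-but-3-en-2-yl butanedioate | C=C[C@H](C)OC(=O)CCC(=O)OCc1ccccc1 | intermediate
16 | benzyl (2S,3E)-5-[(3R)-5,8-bis(benzyloxy)-1-oxo-3,4-dihydro-1H-isochromen-3-yl]pent-3-en-2-yl butanedioate | C[C@@H](/C=C/C[C@@H]1Cc2c(OCc3ccccc3)ccc(OCc3ccccc3)c2C(=O)O1)OC(=O)CCC(=O)OCc1ccccc1 | intermediate
17 | benzyl (2S)-5-[(3R)-5,8-bis(benzyloxy)-1-oxo-3,4-dihydro-1H-isochromen-3-yl]pentan-2-yl butanedioate | C[C@@H](CCC[C@@H]1Cc2c(OCc3ccccc3)ccc(OCc3ccccc3)c2C(=O)O1)OC(=O)CCC(=O)OCc1ccccc1 | intermediate
18 | Aspergimarin B | C[C@@H](CCC[C@@H]1Cc2c(O)ccc(O)c2C(=O)O1)OC(=O)CCC(=O)O | target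

**Totals**
Total step count: 10. Longest linear sequence: 9 steps (steps 1–6, 8, 9, 10 from compound 1); step 7 is the one-step side branch.

**Three steps most likely to fail**

Step 5 (key allylation). The arylacetaldehyde 6 is labile, and the C3 epimer cannot be separated once the remote second centre is attached, so the ee must be secured here (recrystallisation of 12 can raise it). Fallback: it sets out from 6 and comes back at 9. Crude 6 is reduced at once (NaBH4, MeOH, 0 °C) to the bench-stable 2-[3,6-bis(benzyloxy)-2-bromophenyl]ethan-1-ol F1. F1 is then allylated from the alcohol oxidation level by iridium-catalysed transfer-hydrogenative carbonyl allylation (allyl acetate, [Ir(cod)Cl]2, (R)-Cl,MeO-BIPHEP, 4-chloro-3-nitrobenzoic acid, Cs2CO3, THF, 100 °C). The aldehyde then exists only transiently, aryl bromides are tolerated, and the chiral inductor is catalytic. The ligand antipode is my best assignment by analogy and must be fixed by Mosher analysis of 9.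

Step 6 (Br/Li exchange, carboxylation, lactonisation). Risks are anion translocation to a benzyl ether, butylation by n-BuBr and slow closure of the hindered acid. Fallback: it sets out from 9 and comes back at 12 without any new isolated compound. This is a palladium-catalysed intramolecular alkoxycarbonylation (Pd(OAc)2/Xantphos, CO 1 atm, K2CO3, toluene, 90 °C), in which the acyl-palladium intermediate is trapped directly by the C3 hydroxyl, so no organolithium and no free hydroxy acid are involved.

Step 8 (cross-metathesis). Risks are a sluggish, hindered secondary allylic ester and homodimerisation of 12. Fallback: it sets out from 12 and comes back at 17, with the acylation moved behind the C=C bond formation. Cross-metathesis of 12 with the free alcohol 13 (more reactive than its ester; same Ru catalyst) gives (3R)-5,8-bis(benzyloxy)-3-[(2E,4S)-4-hydroxypent-2-en-1-yl]-3,4-dihydro-1H-isochromen-1-one F2. Diimide reduction (TsNHNH2, NaOAc) gives (3R)-5,8-bis(benzyloxy)-3-[(4S)-4-hydroxypentyl]-3,4-dihydro-1H-isochromen-1-one F3. Steglich esterification of F3 with 14 (DCC, DMAP) then gives 17.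

**Further compounds**
F1 | step 5 | 2-[3,6-bis(benzyloxy)-2-bromophenyl]ethan-1-ol | OCCc1c(Br)c(OCc2ccccc2)ccc1OCc1ccccc1
F0 | step 6 | none | none
F2 | step 8 | (3R)-5,8-bis(benzyloxy)-3-[(2E,4S)-4-hydroxypent-2-en-1-yl]-3,4-dihydro-1H-isochromen-1-one | C[C@@H](/C=C/C[C@@H]1Cc2c(OCc3ccccc3)ccc(OCc3ccccc3)c2C(=O)O1)O
F3 | step 8 | (3R)-5,8-bis(benzyloxy)-3-[(4S)-4-hydroxypentyl]-3,4-dihydro-1H-isochromen-1-one | C[C@@H](CCC[C@@H]1Cc2c(OCc3ccccc3)ccc(OCc3ccccc3)c2C(=O)O1)O
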